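The runs come from a simulation with made-up constants, noise included.

**The leftover.** At its last reading, 12.0 min, cedar, the flask in question, still has 38.7% of its charge outside the target column. I must decide whether to leave it until 40 min at this charge or to charge more, as birch did.

| setting | cedar | birch | flask |
|---|---|---|---|
| solid substrate | 0.076 M | 0.15 M | 0.076 M |
| gas | 10 mM (held) | 10 mM (held) | 10 mM (held) |
| remark | the very flask that is asked about, followed so far | run made earlier |  |
| time |  |  | 40 min |

| run | time / min | target / % | solid product / % |
|---|---|---|---|
| cedar | 0.833 | 2.8 | 0.1 |
| cedar | 2.50 | 9.2 | 4.9 |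
| cedar | 4.00 | 17.5 | 13.1 |
| cedar | 6.00 | 28.8 | 24.0 |
| cedar | 10.0 | 49.6 | 46.3 |
| cedar | 12.0 | 61.3 | 57.6 |
| birch | 2.50 | 5.4 | 3.3 |
| birch | 8.00 | 19.6 | 17.1 |
| birch | 15.0 | 39.2 | 36.6 |
| birch | 20.0 | 52.5 | 51.2 |
| birch | 30.0 | 80.9 | 78.3 |
| birch | 40.0 | 93.5 | 92.0 |

(readings scatter by 0.5 percentage points)

- percentages count the solid substrate that a species holds: one self-condensation product counts as two
- target is meant together with its solid product
- solid, in amounts per volume of the solution: solid substrate, solid product
- at the start none of partner is dissolved
- candidate steps: solid substrate <-> dissolved substrate; gas <-> partner; 2 solid substrate -> self-condensation product; solid product <-> target; dissolved substrate + partner -> target; target <-> isomer of the product; partner -> side product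
- at the start none of the solid substrate is in solution
- dissolved substrate means what is dissolved; the solid is not counted in it

* amount of target and solid product together at 40 min, in percent of the solid substrate charged
* concentration of dissolved substrate in solution at 40 min, in percent of saturation

**The pace.** I take the dissolving and the passage of gas into partner as quick. While solid lies in the flask, both reactants should then stay level, and their coupling, the rate-limiting step, should run at a steady pace per volume. Cedar's straight stretch gives 18.2 min as its clearing time, the time the whole charge needs at that steady pace. Birch's stretch gives 36.4 min, twice as long for twice the charge, so across these two runs, with the gas held, clearing time goes with the charge.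

**The decision.** Cedar has 21.8 min to spare after clearing, more than birch's 3.60 min, and birch already reads 93.5% at 40.0 min. So I keep cedar's charge, leave it until 40 min, and expect its target above that reading, with little dissolved substrate remaining.

**The forecast.** It also reads “zero order in charge” and gives 96% (from 90% to 99.5%) and 0.5% (from 0% to 4%), figures where I give a bound.

**The result.** The flask gives 95.8% and 0.771%.

    solid substrate ⇌ dissolved substrate, rate k1*(cs1 - [dissolved substrate]) while solid is left; crystals form when [dissolved substrate] > cs1 (solubility = 31.0 mM, k = 1.50 min⁻¹)
    gas ⇌ partner, rate k2*(csat - [partner]) (kL = 3.10 min⁻¹)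
    2 solid substrate → self-condensation product (k = 0.00220 M⁻¹ min⁻¹)
    solid product ⇌ target, rate k4*(cs4 - [target]) while solid is left; crystals form when [target] > cs4 (solubility = 2.00 mM, k = 3.10 min⁻¹)
    dissolved substrate + partner → target (k = 35.0 M⁻¹ min⁻¹)
    target ⇌ isomer of the product (K = 1.40, k = 0.0840 min⁻¹)
    partner → side product (k = 3.10 min⁻¹)

At 20.0 min, later than the clearing time, the flask holds 0% solid substrate and 9.98% dissolved substrate. The neighbour, this same flask left until 1.0 h, has the same clearing time and is read 41.8 min after it. It keeps 0.0095% of its substrate, solid or dissolved, and its target stands at 96.2%, with 3.73% as isomer of the product.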